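**Retrosynthetic overview**

1. Ring C is the only ring made. It is closed late by joining O1 to ring-A carbon C8a (palladium aryl etherification of a bromo alcohol); C4 is then desilylated and oxidised, and the three methoxymethyl ethers are removed last.
2. The bromo alcohol comes from an auxiliary-controlled syn aldol (C3–C4 bond, C3 stereocentre) between a ring-B arylacetyl oxazolidinone and 2-bromo-4-(methoxymethoxy)benzaldehyde, followed by silylation and reductive removal of the auxiliary.
3. The ring-B arylacetic acid comes from 2,3,4-trihydroxybenzaldehyde: O4-prenylation, aromatic Claisen rearrangement (1,1-dimethylallyl group onto C5′), O4-methylation and one-carbon homologation of the formyl group.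
4. Feature on which the plan rests: O1 bridges the primary carbon C2 and the aromatic carbon C8a of ring A, and the single stereocentre C3 lies between C2 and C4. While C4 is a silylated carbinol, C3 has no acidifying carbonyl and cannot enolise, so the ketone is unveiled only after ring C exists.
5. Rings A and B are bought as benzenoid rings.

Key step: step 12

Remark: the sacrificial C4 oxygen is carried as a tert-butyldimethylsilyl ether, since a smaller trialkylsilyl group would migrate more easily to the primary oxygen under the carbonate base of the ring closure; (R)-4-benzyl-2-oxazolidinone is the antipode that leads to 3S (its syn aldol is 2R,3R at the imide stage, 2S after reduction of C1, 3S in the chromanone).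

**Route**

Step 1
Reactants: 1 2,3,4-trihydroxybenzaldehyde; 2 prenyl bromide
Product: 3 2,3-dihydroxy-4-(3-methylbut-2-enyloxy)benzaldehyde
Conditions: NaHCO3, DMF, 40 °C
Reagents that add atoms: none
Why: Williamson etherification in which hydrogencarbonate ionises only the 4-OH (para to the formyl group and not tied up in the hydrogen bond that holds the 2-OH), so a single prenyl group should go onto O4.

Step 2
Reactants: 3 2,3-dihydroxy-4-(3-methylbut-2-enyloxy)benzaldehyde
Product: 4 2,3-bis(methoxymethoxy)-4-(3-methylbut-2-enyloxy)benzaldehyde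
Conditions: MOMCl, iPr2NEt, DMAP (cat.), CH2Cl2, 0 °C → reflux
Reagents that add atoms: chloromethyl methyl ether, COCCl
Why: O-alkylation of both remaining phenols with the chloromethyl ether and a hindered amine base should give acetals that are stable to the heat, bases, hydrides and palladium used later and are removable with mild acid at the end.

Step 3
Reactants: 4 2,3-bis(methoxymethoxy)-4-(3-methylbut-2-enyloxy)benzaldehyde
Product: 6 4-hydroxy-2,3-bis(methoxymethoxy)-5-(2-methylbut-3-en-2-yl)benzaldehyde, via ortho-dienone 5 (not isolated)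
Conditions: PhNEt2, 190 °C, argon
Reagents that add atoms: none
Why: Aromatic Claisen rearrangement, in which the [3,3] shift delivers the prenyl unit with allylic inversion to C5, the only free ortho position (C3 carries an acetal oxygen), and the dienone tautomerises to the phenol, the basic solvent holding back acid-induced cyclisation of the new ortho-allyl phenol.

Step 4
Reactants: 6 4-hydroxy-2,3-bis(methoxymethoxy)-5-(2-methylbut-3-en-2-yl)benzaldehyde
Product: 7 4-methoxy-2,3-bis(methoxymethoxy)-5-(2-methylbut-3-en-2-yl)benzaldehyde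
Conditions: MeI, K2CO3, DMF, rt → 40 °C
Reagents that add atoms: iodomethane, CI
Why: Williamson methylation of the acidic para-formyl phenol, for which the small electrophile should overcome the flanking tert-alkyl and acetal groups.

Step 5
Reactants: 7 4-methoxy-2,3-bis(methoxymethoxy)-5-(2-methylbut-3-en-2-yl)benzaldehyde
Product: 9 2-[4-methoxy-2,3-bis(methoxymethoxy)-5-(2-methylbut-3-en-2-yl)phenyl]acetonitrile, via N-(1-tosylvinyl)formamide 8 (not isolated)
Conditions: TosMIC, t-BuOK (excess), DME, −50 °C; then MeOH, reflux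
Reagents that add atoms: p-toluenesulfonylmethyl isocyanide, Cc1ccc(cc1)S(=O)(=O)C[N+]#[C-]
Why: Van Leusen reductive cyanation, in which the TosMIC anion adds to the aldehyde, the oxazoline opens under excess butoxide to the N-(1-tosylvinyl)formamide, and methanolysis of the formyl group with loss of sulfinate gives the one-carbon-homologated nitrile, the excess base keeping elimination to a 5-aryloxazole down.

Step 6
Reactants: 9 2-[4-methoxy-2,3-bis(methoxymethoxy)-5-(2-methylbut-3-en-2-yl)phenyl]acetonitrile
Product: 10 2-[4-methoxy-2,3-bis(methoxymethoxy)-5-(2-methylbut-3-en-2-yl)phenyl]acetic acid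
Conditions: KOH, EtOH/H2O, reflux; then 1 M HCl, 0 °C, to pH 4
Reagents that add atoms: water, O; potassium hydroxide, [K+].[OH-]
Why: Base hydrolysis of the nitrile through the primary amide, to which the acetals, the methyl ether and the vinyl group (no allylic hydrogen, so no isomerisation) are inert, with the acid set free cold at pH 4 to spare the acetals.

Step 7
Reactants: 10 2-[4-methoxy-2,3-bis(methoxymethoxy)-5-(2-methylbut-3-en-2-yl)phenyl]acetic acid; 11 (R)-4-benzyl-2-oxazolidinone
Product: 13 (R)-4-benzyl-3-{2-[4-methoxy-2,3-bis(methoxymethoxy)-5-(2-methylbut-3-en-2-yl)phenyl]acetyl}oxazolidin-2-one, via mixed pivalic anhydride 12 (not isolated)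
Conditions: PivCl, Et3N, THF, −20 °C; then 11, LiCl, −20 °C → rt
Reagents that add atoms: none
Why: N-acylation of the oxazolidinone by the mixed pivalic anhydride under LiCl/Et3N activation, with attack at the less hindered arylacetyl carbonyl, a standard strong-base-free way to load arylacetic acids onto the auxiliary.

Step 8
Reactants: 14 2-bromo-4-hydroxybenzaldehyde
Product: 15 2-bromo-4-(methoxymethoxy)benzaldehyde
Conditions: MOMCl, iPr2NEt, CH2Cl2, 0 °C → rt
Reagents that add atoms: chloromethyl methyl ether, COCCl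
Why: Straightforward O-alkylation of the acidic para-formyl phenol to the same acetal type used on ring B, so that all three phenols are released together at the end.

Step 9
Reactants: 13 (R)-4-benzyl-3-{2-[4-methoxy-2,3-bis(methoxymethoxy)-5-(2-methylbut-3-en-2-yl)phenyl]acetyl}oxazolidin-2-one; 15 2-bromo-4-(methoxymethoxy)benzaldehyde
Product: 17 (R)-4-benzyl-3-{(2R,3R)-3-[2-bromo-4-(methoxymethoxy)phenyl]-3-hydroxy-2-[4-methoxy-2,3-bis(methoxymethoxy)-5-(2-methylbut-3-en-2-yl)phenyl]propanoyl}oxazolidin-2-one, via dibutylboron Z-enolate 16 (not isolated)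
Conditions: Bu2BOTf, iPr2NEt, CH2Cl2, 0 °C; then 15, −78 → 0 °C; then pH 7 buffer, MeOH, 30% H2O2, 0 °C
Reagents that add atoms: none
Why: Evans boron syn-aldol, in which soft enolisation gives the Z dibutylboron enolate and this adds to the aldehyde through a closed chair (Zimmerman–Traxler) transition state on the enolate face opposite the benzyl group of the dipole-opposed (R)-auxiliary, setting C2 as R (the future 3S centre) and the sacrificial carbinol C3 as R (syn).

Step 10
Reactants: 17 (R)-4-benzyl-3-{(2R,3R)-3-[2-bromo-4-(methoxymethoxy)phenyl]-3-hydroxy-2-[4-methoxy-2,3-bis(methoxymethoxy)-5-(2-methylbut-3-en-2-yl)phenyl]propanoyl}oxazolidin-2-one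
Product: 18 (R)-4-benzyl-3-{(2R,3R)-3-[2-bromo-4-(methoxymethoxy)phenyl]-3-(tert-butyldimethylsilyloxy)-2-[4-methoxy-2,3-bis(methoxymethoxy)-5-(2-methylbut-3-en-2-yl)phenyl]propanoyl}oxazolidin-2-one
Conditions: TBSOTf, 2,6-lutidine, CH2Cl2, −78 → 0 °C
Reagents that add atoms: tert-butyldimethylsilyl trifluoromethanesulfonate, CC(C)(C)[Si](C)(C)OS(=O)(=O)C(F)(F)F
Why: Silylation of the hindered secondary benzylic alcohol with a silyl triflate and a non-nucleophilic base, kept cold and near stoichiometric so that neither retro-aldol cleavage nor activation of the aryl acetals should set in.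

Step 11
Reactants: 18 (R)-4-benzyl-3-{(2R,3R)-3-[2-bromo-4-(methoxymethoxy)phenyl]-3-(tert-butyldimethylsilyloxy)-2-[4-methoxy-2,3-bis(methoxymethoxy)-5-(2-methylbut-3-en-2-yl)phenyl]propanoyl}oxazolidin-2-one
Product: 19 (2S,3R)-3-[2-bromo-4-(methoxymethoxy)phenyl]-3-(tert-butyldimethylsilyloxy)-2-[4-methoxy-2,3-bis(methoxymethoxy)-5-(2-methylbut-3-en-2-yl)phenyl]propan-1-ol
Conditions: LiBH4, MeOH (1 equiv), THF, 0 °C → rt; then H2O
Reagents that add atoms: none
Why: Reductive cleavage of the N-acyl oxazolidinone by methanol-modified LiBH4 at the exocyclic carbonyl should give the primary alcohol and release the auxiliary, while aryl bromide, silyl ether, acetals and alkene are inert to borohydride and the alpha centre is not epimerised by this non-basic hydride.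

Step 12
Reactants: 19 (2S,3R)-3-[2-bromo-4-(methoxymethoxy)phenyl]-3-(tert-butyldimethylsilyloxy)-2-[4-methoxy-2,3-bis(methoxymethoxy)-5-(2-methylbut-3-en-2-yl)phenyl]propan-1-ol
Product: 20 (3S,4R)-4-(tert-butyldimethylsilyloxy)-7-(methoxymethoxy)-3-[4-methoxy-2,3-bis(methoxymethoxy)-5-(2-methylbut-3-en-2-yl)phenyl]chroman (3,4-trans)
Conditions: Pd(OAc)2 (5 mol%), 2-(di-tert-butylphosphino)-1,1′-binaphthyl (6 mol%), Cs2CO3, toluene, 70 °C, argon
Reagents that add atoms: none
Why: Zerovalent palladium, formed in the flask from Pd(OAc)2 and the phosphine, inserts into the C8a–Br bond, the primary hydroxyl binds and is deprotonated by Cs2CO3, and C–O reductive elimination from the seven-membered aryl palladium alkoxide forms O1–C8a. The closest known reaction type is the palladium-catalysed cyclisation of 3-(2-bromophenyl)propan-1-ols to chromans with di-tert-butyl biarylphosphines. Ring C closes in a 6-exo sense by ipso substitution at C8a and is the only ring formed in the route. No stereocentre is created, and C3 and C4 are inherited unchanged because no bond to either is broken and C3 has no acidifying carbonyl at this oxidation level. The step needs reductive elimination to outrun beta-hydride elimination of the palladium alkoxide, which the bulky electron-rich ligand should secure, and it needs the secondary oxygen to stay passive, which the tert-butyldimethylsilyl group should secure (no beta-hydride pathway, little tendency to migrate under the weak heterogeneous base). The remote vinyl group on a quaternary carbon is too hindered and too distant to compete by Heck insertion.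

Step 13
Reactants: 20 (3S,4R)-4-(tert-butyldimethylsilyloxy)-7-(methoxymethoxy)-3-[4-methoxy-2,3-bis(methoxymethoxy)-5-(2-methylbut-3-en-2-yl)phenyl]chroman
Product: 21 (3S,4R)-7-(methoxymethoxy)-3-[4-methoxy-2,3-bis(methoxymethoxy)-5-(2-methylbut-3-en-2-yl)phenyl]chroman-4-ol
Conditions: TBAF, AcOH, THF, rt → 40 °C
Reagents that add atoms: none
Why: Fluoride-induced Si–O cleavage, buffered with acetic acid so that the medium is neither basic nor acidic enough to ionise the oxygen-activated benzylic C4 position, should leave the acetals untouched.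

Step 14
Reactants: 21 (3S,4R)-7-(methoxymethoxy)-3-[4-methoxy-2,3-bis(methoxymethoxy)-5-(2-methylbut-3-en-2-yl)phenyl]chroman-4-ol
Product: 22 (3S)-7-(methoxymethoxy)-3-[4-methoxy-2,3-bis(methoxymethoxy)-5-(2-methylbut-3-en-2-yl)phenyl]chroman-4-one
Conditions: Dess–Martin periodinane, NaHCO3, CH2Cl2, 0 °C → rt; crude product taken on directly
Reagents that add atoms: none
Why: Dess–Martin oxidation of the secondary benzylic alcohol to the chroman-4-one under buffered, non-basic conditions should not enolise the newly acidified C3–H, so the 3S configuration set in step 9 is carried into the ketone.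

Step 15
Reactants: 22 (3S)-7-(methoxymethoxy)-3-[4-methoxy-2,3-bis(methoxymethoxy)-5-(2-methylbut-3-en-2-yl)phenyl]chroman-4-one
Product: 23 (3S)-3-[2,3-dihydroxy-4-methoxy-5-(2-methylbut-3-en-2-yl)phenyl]-7-hydroxychroman-4-one (CNP0134633.1)
Conditions: HCl (1.25 M in MeOH), THF, 0 °C → rt, reaction stopped as soon as the last acetal is gone
Reagents that add atoms: none
Why: Acid-catalysed acetal exchange with methanol removes the three aryl methoxymethyl groups as dimethoxymethane, and at 0 °C to room temperature enolisation of the aryl ketone is expected to be much slower than this exchange, while the monosubstituted alkene is not protonated and its ortho neighbour O4′ is a methyl ether, so C3 and the 1,1-dimethylallyl group should survive.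

**Compound list**

1 | 2,3,4-trihydroxybenzaldehyde | O=Cc1ccc(O)c(O)c1O | starting material
2 | prenyl bromide (1-bromo-3-methylbut-2-ene) | CC(C)=CCBr | starting material
3 | 2,3-dihydroxy-4-(3-methylbut-2-enyloxy)benzaldehyde | O=Cc1ccc(OCC=C(C)C)c(O)c1O | intermediate
4 | 2,3-bis(methoxymethoxy)-4-(3-methylbut-2-enyloxy)benzaldehyde | O=Cc1ccc(OCC=C(C)C)c(OCOC)c1OCOC | intermediate
5 | 4-formyl-2,3-bis(methoxymethoxy)-6-(2-methylbut-3-en-2-yl)cyclohexa-2,4-dien-1-one (Claisen ortho-dienone, racemic at C6) | O=CC1=CC(C(C)(C)C=C)C(=O)C(OCOC)=C1OCOC | intermediate (not isolated)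
6 | 4-hydroxy-2,3-bis(methoxymethoxy)-5-(2-methylbut-3-en-2-yl)benzaldehyde | O=Cc1cc(C(C)(C)C=C)c(O)c(OCOC)c1OCOC | intermediate
7 | 4-methoxy-2,3-bis(methoxymethoxy)-5-(2-methylbut-3-en-2-yl)benzaldehyde | O=Cc1cc(C(C)(C)C=C)c(OC)c(OCOC)c1OCOC | intermediate
8 | N-{2-[4-methoxy-2,3-bis(methoxymethoxy)-5-(2-methylbut-3-en-2-yl)phenyl]-1-(4-methylphenylsulfonyl)ethenyl}formamide (present as its potassium salt) | O=CNC(=Cc1cc(C(C)(C)C=C)c(OC)c(OCOC)c1OCOC)S(=O)(=O)c2ccc(C)cc2 | intermediate (not isolated)
9 | 2-[4-methoxy-2,3-bis(methoxymethoxy)-5-(2-methylbut-3-en-2-yl)phenyl]acetonitrile | N#CCc1cc(C(C)(C)C=C)c(OC)c(OCOC)c1OCOC | intermediate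
10 | 2-[4-methoxy-2,3-bis(methoxymethoxy)-5-(2-methylbut-3-en-2-yl)phenyl]acetic acid | OC(=O)Cc1cc(C(C)(C)C=C)c(OC)c(OCOC)c1OCOC | intermediate
11 | (R)-4-benzyl-2-oxazolidinone | O=C1N[C@H](Cc2ccccc2)CO1 | starting material
12 | mixed anhydride of acid 10 with pivalic acid | CC(C)(C)C(=O)OC(=O)Cc1cc(C(C)(C)C=C)c(OC)c(OCOC)c1OCOC | intermediate (not isolated)
13 | (R)-4-benzyl-3-{2-[4-methoxy-2,3-bis(methoxymethoxy)-5-(2-methylbut-3-en-2-yl)phenyl]acetyl}oxazolidin-2-one | O=C(Cc1cc(C(C)(C)C=C)c(OC)c(OCOC)c1OCOC)N1[C@H](Cc2ccccc2)COC1=O | intermediate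
14 | 2-bromo-4-hydroxybenzaldehyde | O=Cc1ccc(O)cc1Br | starting material
15 | 2-bromo-4-(methoxymethoxy)benzaldehyde | O=Cc1ccc(OCOC)cc1Br | intermediate
16 | Z dibutylboron enolate of imide 13 (O and aryl cis) | CCCCB(CCCC)O/C(=C\c1cc(C(C)(C)C=C)c(OC)c(OCOC)c1OCOC)N1[C@H](Cc2ccccc2)COC1=O | intermediate (not isolated)
17 | (R)-4-benzyl-3-{(2R,3R)-3-[2-bromo-4-(methoxymethoxy)phenyl]-3-hydroxy-2-[4-methoxy-2,3-bis(methoxymethoxy)-5-(2-methylbut-3-en-2-yl)phenyl]propanoyl}oxazolidin-2-one (syn aldol) | C=CC(C)(C)c1cc([C@@H](C(=O)N2[C@H](Cc3ccccc3)COC2=O)[C@@H](O)c2ccc(OCOC)cc2Br)c(OCOC)c(OCOC)c1OC | intermediate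
18 | tert-butyldimethylsilyl ether of 17 (2R,3R) | C=CC(C)(C)c1cc([C@@H](C(=O)N2[C@H](Cc3ccccc3)COC2=O)[C@@H](O[Si](C)(C)C(C)(C)C)c2ccc(OCOC)cc2Br)c(OCOC)c(OCOC)c1OC | intermediate
19 | (2S,3R)-3-[2-bromo-4-(methoxymethoxy)phenyl]-3-(tert-butyldimethylsilyloxy)-2-[4-methoxy-2,3-bis(methoxymethoxy)-5-(2-methylbut-3-en-2-yl)phenyl]propan-1-ol | C=CC(C)(C)c1cc([C@@H](CO)[C@@H](O[Si](C)(C)C(C)(C)C)c2ccc(OCOC)cc2Br)c(OCOC)c(OCOC)c1OC | intermediate (key-step precursor)
20 | (3S,4R)-4-(tert-butyldimethylsilyloxy)-7-(methoxymethoxy)-3-[4-methoxy-2,3-bis(methoxymethoxy)-5-(2-methylbut-3-en-2-yl)phenyl]chroman (trans) | C=CC(C)(C)c1cc([C@H]2COc3cc(OCOC)ccc3[C@@H]2O[Si](C)(C)C(C)(C)C)c(OCOC)c(OCOC)c1OC | intermediate (key-step product)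
21 | (3S,4R)-7-(methoxymethoxy)-3-[4-methoxy-2,3-bis(methoxymethoxy)-5-(2-methylbut-3-en-2-yl)phenyl]chroman-4-ol | C=CC(C)(C)c1cc([C@H]2COc3cc(OCOC)ccc3[C@@H]2O)c(OCOC)c(OCOC)c1OC | intermediate
22 | (3S)-7-(methoxymethoxy)-3-[4-methoxy-2,3-bis(methoxymethoxy)-5-(2-methylbut-3-en-2-yl)phenyl]chroman-4-one | C=CC(C)(C)c1cc([C@H]2COc3cc(OCOC)ccc3C2=O)c(OCOC)c(OCOC)c1OC | intermediate
23 | (3S)-3-[2,3-dihydroxy-4-methoxy-5-(2-methylbut-3-en-2-yl)phenyl]-7-hydroxychroman-4-one (CNP0134633.1) | C=CC(C)(C)c1cc([C@H]2COc3cc(O)ccc3C2=O)c(O)c(O)c1OC | target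

**Step count and risks**

Total steps: 15. Longest linear sequence: 14 (steps 1–7 and 9–15); step 8 is a one-step side branch.

Steps most likely to fail:

Step 12 (ring closure). The palladium alkoxide may undergo beta-hydride elimination (hydrodebromination of ring A and an aldehyde), oxidative addition at the ortho-branched bromide may be sluggish, or the silyl group may migrate to the primary oxygen. The fallback sets out from 19 and forms the other ether bond of ring C. Miyaura borylation (B2pin2, Pd(dppf)Cl2, KOAc, dioxane, 80 °C) would give (2S,3R)-3-(tert-butyldimethylsilyloxy)-2-[4-methoxy-2,3-bis(methoxymethoxy)-5-(2-methylbut-3-en-2-yl)phenyl]-3-[4-(methoxymethoxy)-2-(4,4,5,5-tetramethyl-1,3,2-dioxaborolan-2-yl)phenyl]propan-1-ol F1. Oxidation (NaBO3·4H2O, THF/H2O, rt) would give the phenol (2S,3R)-3-(tert-butyldimethylsilyloxy)-3-[2-hydroxy-4-(methoxymethoxy)phenyl]-2-[4-methoxy-2,3-bis(methoxymethoxy)-5-(2-methylbut-3-en-2-yl)phenyl]propan-1-ol F2. Mitsunobu cyclisation (PPh3, DIAD, THF, 0 °C → rt) would then join the phenol oxygen to the primary carbon C2, where no stereocentre is involved, and the route is rejoined at 20.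

Step 3 (Claisen rearrangement). The prenyl group may be lost by C–O heterolysis, the ortho-allyl phenol may isomerise further (abnormal Claisen rearrangement to the 1,2-dimethylallyl isomer), or the phenol may cyclise onto the alkene. The fallback sets out from 1 and installs the side chain by cross-coupling instead of a sigmatropic shift. Selective O4-methylation (MeI, Li2CO3, DMF, 40 °C) would give 2,3-dihydroxy-4-methoxybenzaldehyde F3. Acetal protection (MOMCl, iPr2NEt, CH2Cl2) would give 4-methoxy-2,3-bis(methoxymethoxy)benzaldehyde F4. Bromination (NBS, MeCN, 0 °C) at C5, which is ortho to the methoxy group, para to O2 and meta to the formyl group, would give 5-bromo-4-methoxy-2,3-bis(methoxymethoxy)benzaldehyde F5. A branched-selective (gamma) Suzuki–Miyaura coupling with prenylboronic acid pinacol ester (Pd(OAc)2, a biarylphosphine ligand chosen for gamma selectivity, K3PO4, aqueous MeCN) would then attach the 1,1-dimethylallyl group, and the route is rejoined at 7.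

Step 11 (auxiliary removal). Hydride may attack the ring carbonyl of the oxazolidinone instead of the crowded exocyclic acyl carbon (ring-opened hydroxy amide), or conversion may stall. The fallback sets out from 18 and separates cleavage from reduction. LiOH/H2O2 (THF/H2O, 0 °C), which is selective for the exocyclic carbonyl, would give (2R,3R)-3-[2-bromo-4-(methoxymethoxy)phenyl]-3-(tert-butyldimethylsilyloxy)-2-[4-methoxy-2,3-bis(methoxymethoxy)-5-(2-methylbut-3-en-2-yl)phenyl]propanoic acid F6. Activation (isobutyl chloroformate, N-methylmorpholine, THF, −15 °C) would give the mixed isobutyl carbonic anhydride F7, which is reduced in the same flask (NaBH4, H2O, 0 °C) to rejoin the route at 19; borane is avoided because it would hydroborate the vinyl group.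

Further compounds
F1 | step 12 | (2S,3R)-3-(tert-butyldimethylsilyloxy)-2-[4-methoxy-2,3-bis(methoxymethoxy)-5-(2-methylbut-3-en-2-yl)phenyl]-3-[4-(methoxymethoxy)-2-(4,4,5,5-tetramethyl-1,3,2-dioxaborolan-2-yl)phenyl]propan-1-ol | C=CC(C)(C)c1cc([C@@H](CO)[C@@H](O[Si](C)(C)C(C)(C)C)c2ccc(OCOC)cc2B3OC(C)(C)C(C)(C)O3)c(OCOC)c(OCOC)c1OC
F2 | step 12 | (2S,3R)-3-(tert-butyldimethylsilyloxy)-3-[2-hydroxy-4-(methoxymethoxy)phenyl]-2-[4-methoxy-2,3-bis(methoxymethoxy)-5-(2-methylbut-3-en-2-yl)phenyl]propan-1-ol | C=CC(C)(C)c1cc([C@@H](CO)[C@@H](O[Si](C)(C)C(C)(C)C)c2ccc(OCOC)cc2O)c(OCOC)c(OCOC)c1OC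
F3 | step 3 | 2,3-dihydroxy-4-methoxybenzaldehyde | O=Cc1ccc(OC)c(O)c1O
F4 | step 3 | 4-methoxy-2,3-bis(methoxymethoxy)benzaldehyde | O=Cc1ccc(OC)c(OCOC)c1OCOC
F5 | step 3 | 5-bromo-4-methoxy-2,3-bis(methoxymethoxy)benzaldehyde | O=Cc1cc(Br)c(OC)c(OCOC)c1OCOC
F6 | step 11 | (2R,3R)-3-[2-bromo-4-(methoxymethoxy)phenyl]-3-(tert-butyldimethylsilyloxy)-2-[4-methoxy-2,3-bis(methoxymethoxy)-5-(2-methylbut-3-en-2-yl)phenyl]propanoic acid | C=CC(C)(C)c1cc([C@@H](C(=O)O)[C@@H](O[Si](C)(C)C(C)(C)C)c2ccc(OCOC)cc2Br)c(OCOC)c(OCOC)c1OC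
F7 | step 11 | mixed anhydride of acid F6 with isobutyl hydrogen carbonate | C=CC(C)(C)c1cc([C@@H](C(=O)OC(=O)OCC(C)C)[C@@H](O[Si](C)(C)C(C)(C)C)c2ccc(OCOC)cc2Br)c(OCOC)c(OCOC)c1OC
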